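Everything hinges on cutting the C10–C20 bond: the angular methyl is brought in as a methylene delivered onto the C9=C10 alkene of an octalin grown from an anisole. The key step exploits the ring A/ring B fusion carbon C10, whose C20 methyl must lie anti to H5 and 1,3-diaxial to the C19 methyl on C4; a zinc carbenoid tethered to the 8-hydroxyl reaches this congested face and, in one operation, makes C10–C20 plus a temporary C9–C20 bond and fixes C9 and C10. Its precursor is the ring B allylic alcohol (OH anti to H5) with ring A locked as the trans-fused O3/O18 acetonide. Li/NH3 later severs C9–C20, unveiling the methyl and a C8–C9 enolate.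

Key step: step 9

Conventions: labdane numbering is used for every bicyclic compound (C18 = oxygenated carbon on C4, C19 = methyl on C4, C20 = carbon on C10, C17 = exocyclic methylene, C11/C12 = side-chain CH2 groups, C13–C16 = butenolide). "α" is the face that carries C20 in the target (also C19, O3 and C11); "β" is the face of H5, H9 and C18. The target is (3R,4S,5S,9R,10S).

Assumption on the chemistry: the chiral Sc(OTf)3–bipyridine catalyst of step 3 is taken to accept the aryl-conjugated tetrasubstituted enol ether 6 as it does simpler tetrasubstituted silyl enol ethers; the ligand antipode that gives S-configured 8 is to be fixed in a trial run.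

**Step 1**
Reactants: 1 6-methoxy-2-tetralone; 2 iodomethane
Product: 5 rac-6-methoxy-1-methyl-2-tetralone, via pyrrolidine enamine 3 (not isolated), via iminium iodide 4 (not isolated)
Conditions: pyrrolidine, toluene, reflux (Dean–Stark); MeI, MeCN, 60 °C; AcOH/H2O, rt
Reagents that add atoms: iodomethane, CI; water, O
Why: Stork enamine alkylation, in which the enamine forms only toward the benzylic carbon (styrene conjugation) and is mono-C-methylated there before hydrolysis; the new centre is racemic and is flattened again in step 2.

**Step 2**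
Reactants: 5 rac-6-methoxy-1-methyl-2-tetralone
Product: 6 (6-methoxy-1-methyl-3,4-dihydronaphthalen-2-yl)oxytrimethylsilane
Conditions: Me3SiCl, Et3N, DMF, 80 °C
Reagents that add atoms: chlorotrimethylsilane, C[Si](C)(C)Cl
Why: silyl enol ether formation under equilibrating conditions should place the double bond between C3 and C4, where it is tetrasubstituted and conjugated with the anisole ring, so one regioisomer is expected and the racemic C4 centre is erased.

**Step 3**
Reactants: 6 (6-methoxy-1-methyl-3,4-dihydronaphthalen-2-yl)oxytrimethylsilane; 7 formaldehyde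
Product: 8 (S)-1-(hydroxymethyl)-6-methoxy-1-methyl-3,4-dihydronaphthalen-2(1H)-one
Conditions: aq. CH2O (35%), Sc(OTf)3 (10 mol %), 6,6'-bis(1-hydroxy-2,2-dimethylpropyl)-2,2'-bipyridine (single enantiomer, 12 mol %), DME/H2O 9:1, −20 °C
Reagents that add atoms: formaldehyde, C=O
Why: Lewis-acid-catalysed asymmetric Mukaiyama aldol reaction (hydroxymethylation) of a tetrasubstituted silyl enol ether, in which the chiral scandium complex should differentiate the enol ether faces so that quaternary C4 is created with S configuration, while the weakly acidic aqueous medium avoids base-induced retro-aldol loss of formaldehyde.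

**Step 4**
Reactants: 8 (S)-1-(hydroxymethyl)-6-methoxy-1-methyl-3,4-dihydronaphthalen-2(1H)-one
Product: 9 (1S,2R)-1-(hydroxymethyl)-6-methoxy-1-methyl-1,2,3,4-tetrahydronaphthalen-2-ol
Conditions: Me4NBH(OAc)3, MeCN/AcOH 1:1, −20 °C
Reagents that add atoms: none
Why: hydroxyl-directed Evans–Saksena reduction, in which the acetoxyborohydride exchanges onto the C18 hydroxyl and hands hydride to the carbonyl face on which C18 lies, so O3 should end trans to C18 (3R), and the acidic medium suppresses retro-aldol cleavage.

**Step 5**
Reactants: 9 (1S,2R)-1-(hydroxymethyl)-6-methoxy-1-methyl-1,2,3,4-tetrahydronaphthalen-2-ol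
Product: 10 O3/O18-isopropylidene acetal of 9 (anisole acetonide)
Conditions: 2,2-dimethoxypropane, pyridinium p-toluenesulfonate (cat.), acetone, rt
Reagents that add atoms: 2,2-dimethoxypropane, COC(C)(C)OC
Why: acid-catalysed transacetalisation closes the trans 1,3-diol to a trans-fused 2,2-dimethyl-1,3-dioxane with C3–O and C4–C18 both equatorial, which fixes the C19 methyl axial for the later control of C5.

**Step 6**
Reactants: 10 O3/O18-isopropylidene acetal of 9 (anisole acetonide)
Product: 11 8-methoxy-5(10),7-diene acetonide (2,5-dihydroanisole)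
Conditions: Li, NH3(l)/THF, t-BuOH, −78 to −33 °C; MeOH
Reagents that add atoms: none
Why: Birch reduction of an anisole protonates ortho and meta to the methoxy group, leaving the enol ether C7=C8 and the tetrasubstituted C5=C10 alkene, and neither the acetonide nor the non-benzylic C–O bonds are attacked by Li/NH3.

**Step 7**
Reactants: 11 8-methoxy-5(10),7-diene acetonide (2,5-dihydroanisole)
Product: 13 5β-H 9(10)-en-8-one acetonide, via unconjugated 5(10)-en-8-one 12 (not isolated)
Conditions: (CO2H)2 (cat.), acetone/H2O, 0 °C to rt; then NaOMe (cat.), MeOH, rt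
Reagents that add atoms: water, O
Why: mild enol ether hydrolysis in wet acetone (which keeps the acetonide closed) is followed by base-mediated conjugation through the dienolate, and since only the C5 epimer with H5 anti to the axial C19 methyl lets ring A stay a chair fused to the dioxane, reversible protonation should set C5 under thermodynamic control.

**Step 8**
Reactants: 13 5β-H 9(10)-en-8-one acetonide
Product: 14 8α-hydroxy 5β-H 9(10)-ene acetonide (pseudoaxial allylic alcohol)
Conditions: LiBH(s-Bu)3, THF, −78 °C; then NaOH, H2O2, 0 °C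
Reagents that add atoms: none
Why: 1,2-reduction of a β,β-disubstituted cyclohexenone by a bulky trialkylborohydride, which approaches along the equatorial trajectory (avoiding axial H6) and should therefore give the pseudoaxial 8α-alcohol anti to H5, as known for fused 4-en-3-ones.

**Step 9**
Reactants: 14 8α-hydroxy 5β-H 9(10)-ene acetonide (pseudoaxial allylic alcohol); 15 diiodomethane
Product: 17 9α,10α-methano 8α-ol acetonide (C20 bridging C9 and C10), via iodomethylzinc alkoxide 16 (not isolated)
Conditions: Et2Zn, CH2I2, CH2Cl2, −10 °C to rt; aq. NH4Cl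
Reagents that add atoms: diiodomethane, ICI
Why: Et2Zn first turns the C8 hydroxyl into a zinc alkoxide, exchange with CH2I2 gives an iodomethylzinc unit held on that oxygen, and methylene is then passed to C9=C10 in a concerted, stereospecific butterfly-type transition state. The closest known reaction type is the hydroxyl-directed Simmons–Smith cyclopropanation (Furukawa variant) of cyclic allylic alcohols. The three-membered ring closes in a single [2+1] event in which C9–C20 and C10–C20 form together on one face, so no stepwise ring-closure mode is involved. The new stereocentres C9 and C10 are both controlled by the C8 carbinol centre, because the carbenoid can only reach the alkene face syn to the oxygen that carries it. The selectivity needed is facial: the α face, flanked by the axial C19 methyl, is the sterically worse one and should be secured by the pseudoaxial 8α-alkoxide sitting directly over it, the directed pathway being much faster than undirected attack on the β face. Chemoselectivity is not an issue, since C9=C10 is the only alkene and the acetal oxygens are remote and far weaker donors than the alkoxide.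

**Step 10**
Reactants: 17 9α,10α-methano 8α-ol acetonide (C20 bridging C9 and C10)
Product: 18 9α,10α-methano 8-one acetonide (cyclopropyl ketone)
Conditions: Pr4N[RuO4] (5 mol %), N-methylmorpholine N-oxide, 4 Å sieves, CH2Cl2, rt
Reagents that add atoms: none
Why: Ley–Griffith oxidation of a secondary cyclopropyl carbinol under neutral conditions avoids cyclopropylcarbinyl cation chemistry and acetonide loss and touches no stereocentre.

**Step 11**
Reactants: 18 9α,10α-methano 8-one acetonide (cyclopropyl ketone); 19 tert-butyl bromoacetate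
Product: 21 tert-butyl (8-oxo-10α-methyl-decalin-9-yl)acetate acetonide (C9 epimers), via lithium enolate 20 (not isolated)
Conditions: Li, NH3(l)/THF, t-BuOH (1 equiv), −78 °C; NH3 removed; BrCH2CO2t-Bu, THF, −78 to 0 °C
Reagents that add atoms: tert-butyl bromoacetate, CC(C)(C)OC(=O)CBr
Why: dissolving-metal cleavage of a conjugated cyclopropyl ketone should break the exocyclic C9–C20 bond (best overlap with the carbonyl π system, less substituted carbanion), leaving C20 as the α-methyl on C10 with the trans ring fusion and a regiodefined lithium C8–C9 enolate that is C-alkylated at C9 by the activated bromide (reductive alkylation), the C9 configuration being settled in step 12.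

**Step 12**
Reactants: 21 tert-butyl (8-oxo-10α-methyl-decalin-9-yl)acetate acetonide (C9 epimers)
Product: 22 tert-butyl 9β-H (8-oxo-10α-methyl-decalin-9-yl)acetate acetonide
Conditions: KOt-Bu (cat.), t-BuOH/THF, rt
Reagents that add atoms: none
Why: base-mediated epimerisation α to the ketone should converge on the equatorial α-oriented acetate arm, since the axial epimer suffers 1,3-diaxial contacts with H5 and H7 on the trans-decalin, giving the 9β-H configuration of the target.

**Step 13**
Reactants: 22 tert-butyl 9β-H (8-oxo-10α-methyl-decalin-9-yl)acetate acetonide; 23 methyltriphenylphosphonium bromide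
Product: 25 8(17)-methylene tert-butyl ester acetonide, via methylenetriphenylphosphorane 24 (not isolated)
Conditions: Ph3PCH3Br, KOt-Bu, toluene, 90 °C
Reagents that add atoms: methyltriphenylphosphonium bromide, C[P+](c1ccccc1)(c1ccccc1)c1ccccc1.[Br-]
Why: Wittig methylenation with excess ylide in hot toluene suits hindered enolisable ketones, the tert-butyl ester is inert to the ylide, and C9 already holds its thermodynamic configuration so reversible enolisation does no harm.

**Step 14**
Reactants: 25 8(17)-methylene tert-butyl ester acetonide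
Product: 26 12-hydroxy 8(17)-ene acetonide
Conditions: LiAlH4, THF, 0 °C to rt
Reagents that add atoms: none
Why: hydride reduction of the ester gives the primary alcohol, the 1,1-disubstituted alkene and the acetonide being inert to LiAlH4.

**Step 15**
Reactants: 26 12-hydroxy 8(17)-ene acetonide
Product: 27 12-iodo 8(17)-ene acetonide
Conditions: I2, PPh3, imidazole, CH2Cl2, 0 °C to rt
Reagents that add atoms: iodine, [I][I]
Why: Appel-type iodination of an unhindered primary alcohol proceeds by SN2 displacement of the oxyphosphonium group, and imidazole buffers the acid so that acetonide and exocyclic alkene survive.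

**Step 16**
Reactants: 27 12-iodo 8(17)-ene acetonide; 28 4-bromofuran-2(5H)-one
Product: 30 3α,18-O-isopropylidene-labda-8(17),13-dien-15,16-olide, via alkylzinc iodide 29 (not isolated)
Conditions: Zn, LiCl, THF, 40 °C; then 4-bromofuran-2(5H)-one, PdCl2(dppf) (5 mol %), THF, rt to 50 °C
Reagents that add atoms: 4-bromofuran-2(5H)-one, O=C1OCC(Br)=C1
Why: Negishi cross-coupling, in which LiCl-assisted zinc insertion gives a primary alkylzinc that tolerates the lactone and the palladium-catalysed coupling with the β-bromo enoate forms C12–C13 (the bidentate phosphine suppressing β-hydride elimination) without touching any stereocentre.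

**Step 17**
Reactants: 30 3α,18-O-isopropylidene-labda-8(17),13-dien-15,16-olide
Product: 31 3α,18-dihydroxylabda-8(17),13-dien-15,16-olide
Conditions: AcOH/H2O 4:1, rt
Reagents that add atoms: none
Why: hydrolysis of the isopropylidene acetal in aqueous acetic acid is mild enough to leave the exocyclic alkene unisomerised and the butenolide intact.

**Step 18**
Reactants: 31 3α,18-dihydroxylabda-8(17),13-dien-15,16-olide
Product: 32 18-O-(tert-butyldimethylsilyl)-3α-hydroxylabda-8(17),13-dien-15,16-olide
Conditions: t-BuMe2SiCl, imidazole, CH2Cl2, 0 °C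
Reagents that add atoms: tert-butylchlorodimethylsilane, CC(C)(C)[Si](C)(C)Cl
Why: chemoselective silylation, the primary C18 hydroxyl reacting far faster than the secondary C3 hydroxyl flanked by quaternary C4.

**Step 19**
Reactants: 32 18-O-(tert-butyldimethylsilyl)-3α-hydroxylabda-8(17),13-dien-15,16-olide; 33 angelic acid
Product: 35 3α-angeloyloxy-18-O-(tert-butyldimethylsilyl)labda-8(17),13-dien-15,16-olide, via angelic 2,4,6-trichlorobenzoic anhydride 34 (not isolated)
Conditions: angelic acid, 2,4,6-trichlorobenzoyl chloride, Et3N, toluene, rt; then 32, toluene, 75 °C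
Reagents that add atoms: angelic acid, C/C=C(/C)C(=O)O
Why: Yamaguchi-type esterification through the mixed anhydride without a nucleophilic catalyst is known to acylate hindered secondary alcohols with angelic acid without Z-to-E isomerisation to the tiglate, and the C3–O bond is not broken so its configuration is retained.

**Step 20**
Reactants: 35 3α-angeloyloxy-18-O-(tert-butyldimethylsilyl)labda-8(17),13-dien-15,16-olide
Product: 36 (3R,4S,5S,9R,10S)-3-angeloyloxy-18-hydroxylabda-8(17),13-dien-15,16-olide (target)
Conditions: HF·pyridine, pyridine, THF, 0 °C to rt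
Reagents that add atoms: none
Why: fluoride-mediated cleavage of the primary silyl ether under buffered, weakly acidic conditions should avoid O3-to-O18 acyl migration, angelate isomerisation and damage to the butenolide.

**Compound list**

1 | 6-methoxy-2-tetralone | COc1ccc2CC(=O)CCc2c1 | starting material
2 | iodomethane | CI | starting material
3 | 1-(6-methoxy-3,4-dihydronaphthalen-2-yl)pyrrolidine (not isolated) | COc1ccc2c(CCC(N3CCCC3)=C2)c1 | intermediate
4 | 1-(6-methoxy-1-methyl-3,4-dihydronaphthalen-2(1H)-ylidene)pyrrolidinium iodide (not isolated) | COc1ccc2c(CCC(=[N+]3CCCC3)C2C)c1.[I-] | intermediate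
5 | rac-6-methoxy-1-methyl-2-tetralone (racemic) | COc1ccc2c(CCC(=O)C2C)c1 | intermediate
6 | (6-methoxy-1-methyl-3,4-dihydronaphthalen-2-yl)oxytrimethylsilane | COc1ccc2c(CCC(O[Si](C)(C)C)=C2C)c1 | intermediate
7 | formaldehyde | C=O | starting material
8 | (S)-1-(hydroxymethyl)-6-methoxy-1-methyl-3,4-dihydronaphthalen-2(1H)-one | COc1ccc2c(CCC(=O)[C@]2(C)CO)c1 | intermediate
9 | (1S,2R)-1-(hydroxymethyl)-6-methoxy-1-methyl-1,2,3,4-tetrahydronaphthalen-2-ol | COc1ccc2c(CC[C@@H](O)[C@]2(C)CO)c1 | intermediate
10 | anisole acetonide: trans-fused O3/O18-isopropylidene acetal of 9 | COc1ccc2c(CC[C@H]3OC(C)(C)OC[C@]23C)c1 | intermediate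
11 | 8-methoxy-5(10),7-diene acetonide | COC1=CCC2=C(CC[C@H]3OC(C)(C)OC[C@]23C)C1 | intermediate
12 | 5(10)-en-8-one acetonide (not isolated) | O=C1CCC2=C(CC[C@H]3OC(C)(C)OC[C@]23C)C1 | intermediate
13 | 5β-H 9(10)-en-8-one acetonide | O=C1CC[C@H]2C(CC[C@H]3OC(C)(C)OC[C@]23C)=C1 | intermediate
14 | 8α-hydroxy 5β-H 9(10)-ene acetonide (key-step precursor) | O[C@@H]1CC[C@H]2C(CC[C@H]3OC(C)(C)OC[C@]23C)=C1 | intermediate
15 | diiodomethane | ICI | starting material
16 | iodomethylzinc 8α-alkoxide of 14 (not isolated) | IC[Zn]O[C@@H]1CC[C@H]2C(CC[C@H]3OC(C)(C)OC[C@]23C)=C1 | intermediate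
17 | 9α,10α-methano 8α-ol acetonide (key-step product) | O[C@@H]1CC[C@H]2[C@@]3(C[C@H]13)CC[C@H]4OC(C)(C)OC[C@]24C | intermediate
18 | 9α,10α-methano 8-one acetonide | O=C1CC[C@H]2[C@@]3(C[C@H]13)CC[C@H]4OC(C)(C)OC[C@]24C | intermediate
19 | tert-butyl bromoacetate | CC(C)(C)OC(=O)CBr | starting material
20 | lithium 8(9)-enolate of the 10α-methyl trans-decalin acetonide (not isolated) | [Li+].[O-]C=1CC[C@H]2[C@@](C)(CC[C@H]3OC(C)(C)OC[C@]23C)C=1 | intermediate
21 | tert-butyl (8-oxo-10α-methyl-decalin-9-yl)acetate acetonide, C9 epimer mixture | O=C1CC[C@H]2[C@@](C)(CC[C@H]3OC(C)(C)OC[C@]23C)C1CC(=O)OC(C)(C)C | intermediate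
22 | same keto ester with 9β-H (C11 equatorial, α) | O=C1CC[C@H]2[C@@](C)(CC[C@H]3OC(C)(C)OC[C@]23C)[C@@H]1CC(=O)OC(C)(C)C | intermediate
23 | methyltriphenylphosphonium bromide | C[P+](c1ccccc1)(c1ccccc1)c1ccccc1.[Br-] | starting material
24 | methylenetriphenylphosphorane (not isolated) | C=P(c1ccccc1)(c1ccccc1)c1ccccc1 | intermediate
25 | 8(17)-methylene tert-butyl ester acetonide | C=C1CC[C@H]2[C@@](C)(CC[C@H]3OC(C)(C)OC[C@]23C)[C@@H]1CC(=O)OC(C)(C)C | intermediate
26 | 12-hydroxy 8(17)-ene acetonide | C=C1CC[C@H]2[C@@](C)(CC[C@H]3OC(C)(C)OC[C@]23C)[C@@H]1CCO | intermediate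
27 | 12-iodo 8(17)-ene acetonide | C=C1CC[C@H]2[C@@](C)(CC[C@H]3OC(C)(C)OC[C@]23C)[C@@H]1CCI | intermediate
28 | 4-bromofuran-2(5H)-one | O=C1OCC(Br)=C1 | starting material
29 | 12-(iodozincio) 8(17)-ene acetonide (not isolated) | C=C1CC[C@H]2[C@@](C)(CC[C@H]3OC(C)(C)OC[C@]23C)[C@@H]1CC[Zn]I | intermediate
30 | 3α,18-O-isopropylidene-labda-8(17),13-dien-15,16-olide | C=C1CC[C@H]2[C@@](C)(CC[C@H]3OC(C)(C)OC[C@]23C)[C@@H]1CCC1=CC(=O)OC1 | intermediate
31 | 3α,18-dihydroxylabda-8(17),13-dien-15,16-olide | C=C1CC[C@H]2[C@@](C)(CC[C@@H](O)[C@]2(C)CO)[C@@H]1CCC1=CC(=O)OC1 | intermediate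
32 | 18-O-(tert-butyldimethylsilyl)-3α-hydroxylabda-8(17),13-dien-15,16-olide | C=C1CC[C@H]2[C@@](C)(CC[C@@H](O)[C@]2(C)CO[Si](C)(C)C(C)(C)C)[C@@H]1CCC1=CC(=O)OC1 | intermediate
33 | angelic acid, (Z)-2-methylbut-2-enoic acid | C/C=C(/C)C(=O)O | starting material
34 | angelic 2,4,6-trichlorobenzoic anhydride (not isolated) | C/C=C(/C)C(=O)OC(=O)c1c(Cl)cc(Cl)cc1Cl | intermediate
35 | 3α-angeloyloxy-18-O-(tert-butyldimethylsilyl)labda-8(17),13-dien-15,16-olide | C=C1CC[C@H]2[C@@](C)(CC[C@@H](OC(=O)/C(C)=C\C)[C@]2(C)CO[Si](C)(C)C(C)(C)C)[C@@H]1CCC1=CC(=O)OC1 | intermediate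
36 | (3R,4S,5S,9R,10S)-3-angeloyloxy-18-hydroxylabda-8(17),13-dien-15,16-olide | C=C1CC[C@H]2[C@@](C)(CC[C@@H](OC(=O)/C(C)=C\C)[C@]2(C)CO)[C@@H]1CCC1=CC(=O)OC1 | target

**Step count and risks**

Total step count: 20. Longest linear sequence: 20 steps (from 1; all other building blocks are commercial).

Steps most likely to fail:

1. Step 3. The risk is poor enantiofacial discrimination or slow turnover at the congested tetrasubstituted enol ether, with protodesilylation back to racemic ketone competing in the aqueous medium. The fallback sets out from 5 and makes the quaternary centre by carbon–carbon bond formation at palladium instead. A Tsuji–Trost-type asymmetric allylic alkylation of the α-aryl ketone enolate (allyl acetate, [Pd(C3H5)Cl]2, (R,R)- or (S,S)-N,N'-bis(2-diphenylphosphinobenzoyl)-1,2-diaminocyclohexane, NaN(SiMe3)2 or Cs2CO3, DME) should give (R)-1-allyl-6-methoxy-1-methyl-3,4-dihydronaphthalen-2(1H)-one F1. Alkene migration with RuHCl(CO)(PPh3)3 (cat.) in toluene at 80 °C should give the (E)-propenyl ketone F2. Lemieux–Johnson cleavage (OsO4 cat., NaIO4, 2,6-lutidine, dioxane/H2O) should give the keto aldehyde F3. Excess Me4NBH(OAc)3 in MeCN/AcOH should then reduce the aldehyde and, by internal delivery from the new C18 alkoxide, the ketone. The fallback comes back to the route at 9.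

2. Step 11. The risk is slow C-alkylation at C9 beside quaternary C10, so that proton transfer (returning unalkylated ketone), O-alkylation or consumption of the bromoacetate by lithium alkoxide takes over. The fallback sets out from 18. The same Li/NH3 cleavage is run, but the enolate is quenched with allyl bromide, the most reactive and non-enolisable partner for reductive alkylation, to give the 9-allyl 8-ketone acetonide F4. The two-carbon ester arm is then cut out of the allyl group: Lemieux–Johnson cleavage to the keto aldehyde F5, Pinnick oxidation (NaClO2, NaH2PO4, 2-methyl-2-butene, t-BuOH/H2O) to the keto acid F6, and esterification with O-tert-butyl-N,N'-diisopropylisourea in CH2Cl2. The fallback comes back to the route at 21, and step 12 then equilibrates C9.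

3. Step 16. The risk is incomplete zinc insertion, β-hydride elimination from the alkylpalladium intermediate, or degradation of the bromofuranone by the organometallic. The fallback sets out from 27 and builds the butenolide by polar chemistry instead of cross-coupling. Alkylation of 2-lithio-1,3-dithiane (THF, −30 °C) should give the 2-alkyl-1,3-dithiane F7. Relithiation (n-BuLi, THF, −20 °C) and quenching with monomeric formaldehyde should give the 2-alkyl-2-(hydroxymethyl)-1,3-dithiane F8. Unmasking with MeI and CaCO3 in aqueous MeCN should give the 1-hydroxy-2-ketone F9. The Bestmann ylide Ph3P=C=C=O in toluene at 80 °C should then acylate the hydroxyl and close the ring by intramolecular Wittig reaction. The fallback comes back to the route at 30.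

**Further compounds**

F1 | step 3 | (R)-1-allyl-6-methoxy-1-methyl-3,4-dihydronaphthalen-2(1H)-one | COc1ccc2c(CCC(=O)[C@]2(C)CC=C)c1
F2 | step 3 | (R,E)-6-methoxy-1-methyl-1-(prop-1-enyl)-3,4-dihydronaphthalen-2(1H)-one | COc1ccc2c(CCC(=O)[C@]2(C)/C=C/C)c1
F3 | step 3 | (S)-6-methoxy-1-methyl-2-oxo-1,2,3,4-tetrahydronaphthalene-1-carbaldehyde | COc1ccc2c(CCC(=O)[C@]2(C)C=O)c1
F4 | step 11 | 9-allyl 8-oxo-10α-methyl-decalin acetonide (C9 epimers) | O=C1CC[C@H]2[C@@](C)(CC[C@H]3OC(C)(C)OC[C@]23C)C1CC=C
F5 | step 11 | (8-oxo-10α-methyl-decalin-9-yl)acetaldehyde acetonide (C9 epimers) | O=C1CC[C@H]2[C@@](C)(CC[C@H]3OC(C)(C)OC[C@]23C)C1CC=O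
F6 | step 11 | (8-oxo-10α-methyl-decalin-9-yl)acetic acid acetonide (C9 epimers) | O=C1CC[C@H]2[C@@](C)(CC[C@H]3OC(C)(C)OC[C@]23C)C1CC(=O)O
F7 | step 16 | 2-alkyl-1,3-dithiane (C13 as dithiane carbon) of the 8(17)-ene acetonide | C=C1CC[C@H]2[C@@](C)(CC[C@H]3OC(C)(C)OC[C@]23C)[C@@H]1CCC1SCCCS1
F8 | step 16 | 2-alkyl-2-(hydroxymethyl)-1,3-dithiane of the 8(17)-ene acetonide | C=C1CC[C@H]2[C@@](C)(CC[C@H]3OC(C)(C)OC[C@]23C)[C@@H]1CCC1(CO)SCCCS1
F9 | step 16 | 16-hydroxy-13-oxo 8(17)-ene acetonide (1-hydroxy-2-ketone) | C=C1CC[C@H]2[C@@](C)(CC[C@H]3OC(C)(C)OC[C@]23C)[C@@H]1CCC(=O)CO
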